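The runs were generated by integration on assumed constants, noise included.

Target does not last in either earlier run: it fades while the isomer of the product takes over, and the two settle into a steady ratio. Asked is the isomer's share of that pair.

| flask | starting material | protic impurity | remark | time |
|---|---|---|---|---|
| violet | 5 mM | 0.20 mM | run made earlier |  |
| blue | 20 mM | 0.20 mM | run made earlier |  |
| flask | 10 mM | 0.200 mM |  | 1.0 h |

- violet (time / min: isomer of the product / %, target / %): 4.00: 25.5, 24.7; 8.00: 38.8, 9.1; 15.0: 41.1, 2.8; 25.0: 38.4, 1.2; 50.0: 29.7, 0.9
- blue (time / min: isomer of the product / %, target / %): 10.0: 42.2, 5.7; 20.0: 41.1, 1.1; 30.0: 37.4, 0.9; 40.0: 33.6, 1.1; 50.0: 30.5, 1.0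

(standard deviation of a reading: 0.3 percentage points)

- share of isomer of the product in isomer of the product plus target at 1.5 s
- share of isomer of the product in isomer of the product plus target at 80 s
- share of isomer of the product in isomer of the product plus target at 1.0 h



A first estimate comes from the last blue reading, where the isomer holds 96.8 % of the pair. The last violet reading gives 97.1 %, and the new flask's charge lies between those of the two runs, with the same protic impurity. Putting the first estimate back into the violet run, the target's excess over its late part of the pair shrinks between 8.00 min and 15.0 min at 0.228 min⁻¹, a relaxation time of 4.38 min. Going round once more, that rate leaves an excess of 0.327 % of the pair in the violet reading at 25.0 min, so that reading is set aside.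

The weak link is a single target reading of 1.0 % carrying a scatter of 0.3 percentage points. Pooling 4 late readings, violet at 50.0 min and blue from 30.0 min on, cuts the scatter of the mean target to half. Pooled they give 97.1 %: the plateau share, the part the isomer holds of isomer plus target once relaxation is over. The flask's 1.0 h is longer than the relaxation time, so this is the number committed to for 1.0 h. The times 1.5 s and 80 s lie before the first reading, and the plateau share says nothing of them.

The forecast gave 1 %, 18 % and 97.1 %, saying of the plateau that “this looks like equilibrium”.

The flask gives 1.90 %, 19.6 % and 96.4 %, the last 0.70 points below the plateau share read from the earlier runs.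

    starting material ⇌ other conformer (K = 0.0100, k = 0.0110 s⁻¹)
    starting material → target (k = 0.00630 s⁻¹)
    other conformer → isomer of the product (k = 0.0200 s⁻¹)
    target ⇌ isomer of the product (K = 13.0, k = 0.00410 s⁻¹)
    target → over-reaction product (k = 0.00450 s⁻¹)
    starting material + protic impurity → quenched substrate (k = 220 M⁻¹ s⁻¹)

At 1.00 h the flask makes target at 0.964 of the rate at which it uses it up, each step taken net, nearly a quasi-steady state, and the half-life of relaxation between target and isomer by that step alone, both ways together, is 2.62 min, short against that time. At 0.0300 h target already passes into over-reaction product 1.1 times as fast as into the isomer, forward steps taken. The neighbour flask with 40 mM of starting material holds 28.0 % of its charge as isomer at 1.00 h, so the plateau share puts its target at 0.836 % of the charge; it holds 1.05 %.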